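## Analysis of the target

Compound 23 is a flavonol: a 4H-chromen-4-one (benzo ring A fused to pyranone ring C) with a 3,5-dihydroxy-4-methoxyphenyl group (ring B) at C2 and a hydroxyl at C3. Ring A carries oxygen at four of its six carbons (O1 at C8a, OH at C8, OMe at C7, OH at C5), and C6 is its only CH. There is no stereocentre and no geometric or axial isomerism, so the task is one of substitution pattern and oxidation level. The sensitive parts are the 5,8-hydroquinone (para-dihydroxy, easily oxidised to the quinone in air, most of all in base) and the 3-hydroxy-4-pyranone enol. Two methyl ethers (C7, C4') must stay distinct from five free hydroxyls, which rules out a late global demethylation. The difficulty is ring A: a 5,7,8-trioxygenated ring with a single methyl ether at C7 is not a phloroglucinol pattern, and classical routes reach it only by a late oxidation at C8. The strategy reads ring A as a hydroquinone built de novo. C5–O and C8–O are para, C7 bears OMe and C6 bears H, so C5–C8 map onto a 4-methoxy-2-silyloxyfuran. C4a and C8a, which carry the C4 acyl carbon and O1, map onto an acyl alkyne whose other terminus bears a leaving group for O1.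

## Retrosynthetic reasoning

**23 from 22.** The five hydroxyls are unveiled last, all from benzyl ethers, because the free 5,8-hydroquinone should not pass through any basic or oxidising step. The two methyl ethers are not touched by hydrogenolysis, so the OMe/OH pattern of 23 is fixed by the choice of starting materials.

**22 from 21 (O1–C8a).** Ring C is opened at the aryl–oxygen bond. The forward reaction is an intramolecular O-arylation of the enol oxygen of diketone 21 on the aryl bromide. This cut is chosen because the bromine arrives at C8a for free, as a substituent of the alkyne in the ring A construction. The C5 oxygen is a benzyl ether at this stage, so the enol oxygen has only one place to close and the wrong-way pyranone (through the C5 oxygen) cannot form.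

**21 from 15 and 19 (C2–C3).** The diketone is cut between the benzyloxy-bearing carbon and the ring B carbonyl. The forward step is C-acylation of the enolate 20 of ketone 15 by acid chloride 19. The C3 oxygen is present from the start as the benzyloxy group of the ketone side chain, so no oxidation at C3 is needed later. Ring B comes from 16 by benzylation (17), saponification (18) and chloride formation (19).

**15 from 12.** This is protecting-group work only. The free C8 hydroxyl of 12 is benzylated, and the silyl group on the C5 oxygen is exchanged for benzyl in the same flask. A silyl aryl ether next to the ketone would be at risk under the basic, hot conditions of ring closure, and a free C5 phenoxide there could close ring C the wrong way. With benzyl everywhere, one final step removes all protecting groups.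

**12 from 2 and 10 (C5–C4a and C8–C8a).** This is the disconnection that defines the route. Ring A is cut into furan 2 (C5, C6, C7, C8 and the oxygen that becomes C8–OH) and bromoynone 10 (C4a, C8a, the C4 carbonyl and C3 with its oxygen). The forward reaction must give one regioisomer, with the acyl group next to the silyloxy carbon and bromine next to the new hydroxyl, and must open the oxygen bridge of cycloadduct 11 towards the aromatic ring. Cutting here gives two small, cheap precursors, and it puts the uncertain step early, on simple material.

**2 from 1; 10 from 8, 4, 5 and 3.** Furan 2 is the silyl dienol ether of tetronate 1, one step. The bromoynone 10 comes from silyl ynone 8 by bromodesilylation, and 8 from Weinreb amide 4 and alkyne 5 (through 6 and 7). Amide 4 comes from acid chloride 3. The Weinreb route is preferred to a Lewis-acid acylation of a silylalkyne because the benzyl ether of 3 would not be safe with a strong Lewis acid.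

## Alternatives that were turned down

**Alternative 1: aryne insertion into a propiolic acid C–O bond.** The disconnection cuts C8a–O1 and C4a–C4. In the forward key step, fluoride releases the aryne from silyl triflate A3, the carboxylate of arylpropiolic acid A2 adds to it, and the aryl anion takes over the acyl group to give hydroxyaryl ynone A1.
- For it: the step is convergent and its regiochemistry is sound, since the oxygen adds to the aryne carbon remote from the flanking methoxy group. A1 closes to flavone A4 in one more step, so rings A, B and C are assembled faster than in the chosen route.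
- Against it: A4 has a 5,7-dimethoxy ring A. It lacks the C8 oxygen and the C3 oxygen, and it has a methyl ether where 23 has the C5 hydroxyl. Three late corrections are therefore needed on an advanced flavone: peri-selective demethylation at C5, an Elbs-type oxidation at C8 (para to the freed hydroxyl, typically inefficient) and hydroxylation at C3. The 6-endo against 5-exo closure of A1 also needs control, and A3 itself takes several steps.
- Comparison: Alternative 1 is stronger in convergence and in speed to the tricyclic skeleton. The chosen strategy instead has every ring A oxygen and the C3 oxygen in place from the precursors, with no oxidation after the key step.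

**Alternative 2: oxa-Michael–Henry annulation to a 3-nitrochromene.** The disconnection cuts O1–C2 and C3–C4. An amine base adds the phenoxide of salicylaldehyde A6 to nitrostyrene A7, the nitronate closes on the aldehyde, and dehydration gives racemic 3-nitro-2H-chromene A5.
- For it: the key step is very reliable, the two components are simple, and ring C is closed in one operation.
- Against it: A5 is at the wrong oxidation level at three places. C4 is a CH and must become the carbonyl, the nitro group at C3 must be turned into a hydroxyl, and C2 is sp3 and must be dehydrogenated. Its stereocentre is made only to be destroyed. Ring A is again the 5,7-dimethoxy pattern, so the C8 oxidation and the C5 demethylation of Alternative 1 return as well.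
- Comparison: Alternative 2 has the safer key step. The chosen strategy has the less certain key step but a much shorter and redox-neutral path after it.

**Alternative 3: squarate ring expansion to the hydroquinone ring A.** The disconnection cuts C5–C4a. Lithiated pyranone A11 adds to semisquarate A10 to give cyclobutenone A9. On heating, A9 opens to a dienylketene whose ketene carbon bonds to the pyranone C5, giving hydroquinone A8.
- For it: like the chosen route, it builds ring A de novo as the 5,8-hydroquinone with the C7 methoxy group in place. A8 is one hydrogenolysis away from 23, so the endgame is shorter than in the chosen route, and the plan is more convergent.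
- Against it: it needs A11, a fully substituted pyranone that takes several steps to make, and its metalation at C6. A metalated 4-pyranone is a fragile nucleophile, prone to ring opening and self-addition. The addition to A10 must choose one of two carbonyl groups. The uncertain step comes late, on valuable material, and it delivers the unprotected, air-sensitive hydroquinone directly.
- Comparison: Alternative 3 is as strong as the chosen strategy on the oxygenation pattern and stronger on step count after the key step. The chosen strategy offers precursors that are one and three steps from catalogue compounds, a key step that is tested early and cheaply, and a hydroquinone that stays protected until the last step.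

Key step: step 5

Assumption: 1, 3, 5 and 16 are taken as catalogue compounds. Compounds 7, 11 and 21 are racemic and their stereocentres are lost later, so no stereocontrol is required anywhere.

## Steps

Step 1
Reactants: 1 4-methoxyfuran-2(5H)-one (methyl tetronate)
Product: 2 2-(tert-butyldimethylsilyloxy)-4-methoxyfuran
Conditions: TBSOTf, Et3N, CH2Cl2, 0 °C to rt; pentane extraction, short-path distillation
Reagents that add atoms: tert-butyldimethylsilyl trifluoromethanesulfonate, CC(C)(C)[Si](C)(C)OS(=O)(=O)C(F)(F)F
Why: Soft enolisation of a butenolide: the silyl triflate activates the lactone carbonyl, the amine removes a C5 proton, and aromatisation to the furan drives O-silylation (silyl dienol ether formation).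

Step 2
Reactants: 3 benzyloxyacetyl chloride
Product: 4 2-(benzyloxy)-N-methoxy-N-methylacetamide
Conditions: MeNH(OMe)·HCl, pyridine, CH2Cl2, 0 °C to rt
Reagents that add atoms: N,O-dimethylhydroxylamine hydrochloride, CNOC.Cl
Why: Acylation of an amine by an acid chloride gives the Weinreb amide; pyridine is used instead of a trialkylamine so that no benzyloxyketene forms.

Step 3
Reactants: 5 ethynyltrimethylsilane; 4 2-(benzyloxy)-N-methoxy-N-methylacetamide
Product: 8 1-(benzyloxy)-4-(trimethylsilyl)but-3-yn-2-one, via lithium (trimethylsilyl)acetylide 6 (not isolated), via tetrahedral lithium alkoxide adduct 7 (not isolated)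
Conditions: n-BuLi, THF, −78 °C; then 4, −78 to 0 °C; poured into cold 1 M HCl
Reagents that add atoms: none
Why: Weinreb ketone synthesis: acetylide 6 adds once, the chelated adduct 7 holds until the quench, and the acidic quench keeps the released amine protonated so that it cannot add to the ynone.

Step 4
Reactants: 8 1-(benzyloxy)-4-(trimethylsilyl)but-3-yn-2-one
Product: 10 1-(benzyloxy)-4-bromobut-3-yn-2-one, via silver acetylide 9 (not isolated)
Conditions: NBS, AgNO3 (10 mol %), acetone, rt, dark; used at once
Reagents that add atoms: N-bromosuccinimide, O=C1CCC(=O)N1Br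
Why: Silver-catalysed bromodesilylation of an alkynylsilane: the silver acetylide 9 is brominated by NBS and the silver salt is returned; the conditions are neutral and leave the ketone and the benzyl ether alone.

Step 5
Reactants: 2 2-(tert-butyldimethylsilyloxy)-4-methoxyfuran; 10 1-(benzyloxy)-4-bromobut-3-yn-2-one
Product: 12 2-(benzyloxy)-1-[2-bromo-6-(tert-butyldimethylsilyloxy)-3-hydroxy-4-methoxyphenyl]ethan-1-one, via 7-oxanorbornadiene cycloadduct 11 (not isolated)
Conditions: 2 (1.3 equiv, freshly distilled), toluene, −20 °C to rt, dark; then filtration through SiO2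
Reagents that add atoms: none
Why: This is a normal-electron-demand (4+2) cycloaddition of an electron-rich 2-silyloxyfuran to an acyl alkyne followed by opening of the oxygen bridge, the known way from 2-alkoxy- and 2-silyloxyfurans and acetylenic carbonyl compounds to para-oxygenated phenols; 3-halopropiolates are established furan dienophiles, but this furan and bromoynone have not been combined. Ring A is closed by one intermolecular cycloaddition that forms C8–C8a and C5–C4a, probably asynchronously with C8–C8a leading. The regiochemistry that is needed follows from the polarisation of both partners: the unsubstituted furan C5 has the largest HOMO coefficient (it is the β-carbon of the methoxy enol ether and the vinylogous terminus of the silyl ketene acetal), and the bromine-bearing β-carbon of 10 has the largest LUMO coefficient, so the acyl carbon ends next to the silyloxy carbon and bromine next to the bridgehead CH. In 11 the C–O bond at the silyloxy bridgehead ionises, because the cation is an oxocarbenium ion that is also allylic to the methoxy enol ether; the bridge oxygen stays on the other bridgehead, whose proton is lost on aromatisation, so C8 carries OH and C5 keeps its silyl ether. No stereocentre remains, since both bridgehead centres of racemic 11 are destroyed on aromatisation. The furan is used in slight excess so that phenol 12 does not add to unreacted 10. If part of the silyl group is lost, the resulting hydroquinone is taken into step 6, which converts it into the same compound 15.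

Step 6
Reactants: 12 2-(benzyloxy)-1-[2-bromo-6-(tert-butyldimethylsilyloxy)-3-hydroxy-4-methoxyphenyl]ethan-1-one
Product: 15 2-(benzyloxy)-1-[3,6-bis(benzyloxy)-2-bromo-4-methoxyphenyl]ethan-1-one, via benzyl silyl ether 13 (not isolated), via cesium phenoxide 14 (not isolated)
Conditions: BnBr, K2CO3, DMF, rt, Ar; then CsF, rt to 40 °C
Reagents that add atoms: benzyl bromide, BrCc1ccccc1
Why: Williamson etherification of the free phenol, then fluoride cleaves the aryl silyl ether and the phenoxide 14 is benzylated in the same flask; in this order no free hydroquinone stands in base, and the benzyl group at the C5 oxygen withstands steps 10 and 11 and blocks the wrong ring closure.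

Step 7
Reactants: 16 methyl 3,5-dihydroxy-4-methoxybenzoate
Product: 17 methyl 3,5-bis(benzyloxy)-4-methoxybenzoate
Conditions: BnBr, K2CO3, DMF, 60 °C
Reagents that add atoms: benzyl bromide, BrCc1ccccc1
Why: Williamson etherification of both phenols; the ester is inert to carbonate.

Step 8
Reactants: 17 methyl 3,5-bis(benzyloxy)-4-methoxybenzoate
Product: 18 3,5-bis(benzyloxy)-4-methoxybenzoic acid
Conditions: LiOH, THF/MeOH/H2O, 50 °C; then 1 M HCl
Reagents that add atoms: lithium hydroxide, [Li+].[OH-]
Why: Saponification of an unhindered methyl benzoate; the benzyl and methyl ethers are stable to hydroxide.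

Step 9
Reactants: 18 3,5-bis(benzyloxy)-4-methoxybenzoic acid
Product: 19 3,5-bis(benzyloxy)-4-methoxybenzoyl chloride
Conditions: (COCl)2, DMF (cat.), CH2Cl2, 0 °C to rt; evaporated and used crude
Reagents that add atoms: oxalyl chloride, ClC(=O)C(=O)Cl
Why: Acid chloride formation through the Vilsmeier-type chloroiminium catalyst; the by-products are gases.

Step 10
Reactants: 15 2-(benzyloxy)-1-[3,6-bis(benzyloxy)-2-bromo-4-methoxyphenyl]ethan-1-one; 19 3,5-bis(benzyloxy)-4-methoxybenzoyl chloride
Product: 21 2-(benzyloxy)-1-[3,6-bis(benzyloxy)-2-bromo-4-methoxyphenyl]-3-[3,5-bis(benzyloxy)-4-methoxyphenyl]propane-1,3-dione, via lithium enolate 20 (not isolated)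
Conditions: LiHMDS (2.2 equiv), THF, −78 °C; then 19, −78 to 0 °C; 1 M HCl
Reagents that add atoms: none
Why: Claisen-type C-acylation of a ketone lithium enolate by an aroyl chloride; the chelated α-alkoxy enolate 20 reacts at carbon, and the second equivalent of base takes the acidic diketone out of the equilibrium as its enolate. The aryl bromide has no ortho hydrogen, so no aryne can form.

Step 11
Reactants: 21 2-(benzyloxy)-1-[3,6-bis(benzyloxy)-2-bromo-4-methoxyphenyl]-3-[3,5-bis(benzyloxy)-4-methoxyphenyl]propane-1,3-dione
Product: 22 3,5,8-tris(benzyloxy)-2-[3,5-bis(benzyloxy)-4-methoxyphenyl]-7-methoxy-4H-chromen-4-one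
Conditions: CuI (10 mol %), 1,10-phenanthroline (20 mol %), K2CO3, DMF, 100 °C, Ar
Reagents that add atoms: none
Why: Intramolecular Ullmann-type O-arylation of a 1-(2-bromoaryl)-1,3-diketone: the enolate oxygen on the ring B carbonyl displaces bromide at C8a in a 6-membered closure (O1–C8a) to give the chromen-4-one; the copper catalyst is added because the bromide sits on an electron-rich, doubly ortho-substituted ring.

Step 12
Reactants: 22 3,5,8-tris(benzyloxy)-2-[3,5-bis(benzyloxy)-4-methoxyphenyl]-7-methoxy-4H-chromen-4-one
Product: 23 3,5,8-trihydroxy-2-(3,5-dihydroxy-4-methoxyphenyl)-7-methoxy-4H-chromen-4-one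
Conditions: H2 (1 atm), Pd/C (10 %), EtOAc/MeOH, rt; filtration and evaporation under Ar
Reagents that add atoms: none
Why: Hydrogenolysis of five benzyl ethers (four aryl, one enol) over palladium on carbon; the methyl ethers and the pyranone double bond are not affected under these mild conditions.

## Compound list

1 | 4-methoxyfuran-2(5H)-one (methyl tetronate) | COC1=CC(=O)OC1 | starting material
2 | 2-(tert-butyldimethylsilyloxy)-4-methoxyfuran | COc1coc(O[Si](C)(C)C(C)(C)C)c1 | intermediate
3 | benzyloxyacetyl chloride | O=C(Cl)COCc1ccccc1 | starting material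
4 | 2-(benzyloxy)-N-methoxy-N-methylacetamide | CON(C)C(=O)COCc1ccccc1 | intermediate
5 | ethynyltrimethylsilane | C#C[Si](C)(C)C | starting material
6 | lithium (trimethylsilyl)acetylide | [Li]C#C[Si](C)(C)C | intermediate (not isolated)
7 | lithium 1-(benzyloxy)-2-[methoxy(methyl)amino]-4-(trimethylsilyl)but-3-yn-2-olate (racemic) | [Li]OC(COCc1ccccc1)(C#C[Si](C)(C)C)N(C)OC | intermediate (not isolated)
8 | 1-(benzyloxy)-4-(trimethylsilyl)but-3-yn-2-one | C[Si](C)(C)C#CC(=O)COCc1ccccc1 | intermediate
9 | [4-(benzyloxy)-3-oxobut-1-yn-1-yl]silver | O=C(C#C[Ag])COCc1ccccc1 | intermediate (not isolated)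
10 | 1-(benzyloxy)-4-bromobut-3-yn-2-one | O=C(C#CBr)COCc1ccccc1 | intermediate
11 | 2-(benzyloxy)-1-[3-bromo-1-(tert-butyldimethylsilyloxy)-5-methoxy-7-oxabicyclo[2.2.1]hepta-2,5-dien-2-yl]ethan-1-one (racemic; the oxygen bridge fixes the relative configuration of the two bridgeheads) | COC1=CC2(O[Si](C)(C)C(C)(C)C)OC1C(Br)=C2C(=O)COCc1ccccc1 | intermediate (not isolated)
12 | 2-(benzyloxy)-1-[2-bromo-6-(tert-butyldimethylsilyloxy)-3-hydroxy-4-methoxyphenyl]ethan-1-one | COc1cc(O[Si](C)(C)C(C)(C)C)c(C(=O)COCc2ccccc2)c(Br)c1O | intermediate
13 | 2-(benzyloxy)-1-[3-(benzyloxy)-2-bromo-6-(tert-butyldimethylsilyloxy)-4-methoxyphenyl]ethan-1-one | COc1cc(O[Si](C)(C)C(C)(C)C)c(C(=O)COCc2ccccc2)c(Br)c1OCc1ccccc1 | intermediate (not isolated)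
14 | cesium 2-[(benzyloxy)acetyl]-4-(benzyloxy)-3-bromo-5-methoxyphenoxide | COc1cc([O-])c(C(=O)COCc2ccccc2)c(Br)c1OCc1ccccc1.[Cs+] | intermediate (not isolated)
15 | 2-(benzyloxy)-1-[3,6-bis(benzyloxy)-2-bromo-4-methoxyphenyl]ethan-1-one | COc1cc(OCc2ccccc2)c(C(=O)COCc2ccccc2)c(Br)c1OCc1ccccc1 | intermediate
16 | methyl 3,5-dihydroxy-4-methoxybenzoate | COC(=O)c1cc(O)c(OC)c(O)c1 | starting material
17 | methyl 3,5-bis(benzyloxy)-4-methoxybenzoate | COC(=O)c1cc(OCc2ccccc2)c(OC)c(OCc2ccccc2)c1 | intermediate
18 | 3,5-bis(benzyloxy)-4-methoxybenzoic acid | OC(=O)c1cc(OCc2ccccc2)c(OC)c(OCc2ccccc2)c1 | intermediate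
19 | 3,5-bis(benzyloxy)-4-methoxybenzoyl chloride | ClC(=O)c1cc(OCc2ccccc2)c(OC)c(OCc2ccccc2)c1 | intermediate
20 | lithium (Z)-enolate of 15 (chelated geometry assumed; it has no bearing on the outcome) | [Li]O/C(=C\OCc1ccccc1)c1c(Br)c(OCc2ccccc2)c(OC)cc1OCc1ccccc1 | intermediate (not isolated)
21 | 2-(benzyloxy)-1-[3,6-bis(benzyloxy)-2-bromo-4-methoxyphenyl]-3-[3,5-bis(benzyloxy)-4-methoxyphenyl]propane-1,3-dione (racemic, in equilibrium with its enol) | COc1cc(OCc2ccccc2)c(C(=O)C(OCc2ccccc2)C(=O)c2cc(OCc3ccccc3)c(OC)c(OCc3ccccc3)c2)c(Br)c1OCc1ccccc1 | intermediate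
22 | 3,5,8-tris(benzyloxy)-2-[3,5-bis(benzyloxy)-4-methoxyphenyl]-7-methoxy-4H-chromen-4-one | COc1cc(OCc2ccccc2)c2c(=O)c(OCc3ccccc3)c(-c3cc(OCc4ccccc4)c(OC)c(OCc4ccccc4)c3)oc2c1OCc1ccccc1 | intermediate
23 | 3,5,8-trihydroxy-2-(3,5-dihydroxy-4-methoxyphenyl)-7-methoxy-4H-chromen-4-one | COc1cc(O)c2c(=O)c(O)c(-c3cc(O)c(OC)c(O)c3)oc2c1O | target

## Step count and risks

Total: 12 steps. Longest linear sequence: 8 steps (steps 2, 3, 4, 5, 6, 10, 11, 12, from 3 to 23).

**Step 5 (key step).** The most likely failure is that the reaction leaves the cycloaddition path: the furan C5 adds to the bromine-bearing carbon and bromide is then lost (alkynylation of the furanone), or the zwitterion collapses to a Michael adduct without forming the second bond. Decomposition of the bromoynone before it reacts and leakage to the other regioisomer are further possibilities. The cause in each case is the bromine on the dienophile, which is both a leaving group and a perturbation of the alkyne polarisation.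
Fallback, from 4 and 2, returning at 12: the bromine is taken off the dienophile and introduced afterwards. Ethynylmagnesium bromide is added to 4 (THF, 0 °C, acidic quench) to give 1-(benzyloxy)but-3-yn-2-one F1. F1 and 2 undergo the same cycloaddition and bridge opening, now of a plain terminal ynone, to give 2-(benzyloxy)-1-[2-(tert-butyldimethylsilyloxy)-5-hydroxy-4-methoxyphenyl]ethan-1-one F2. F2 is then brominated ortho to its free hydroxyl (NBS, catalytic i-Pr2NH, CH2Cl2, 0 °C). The para position and one ortho position of that phenol are blocked, so the amine-mediated ortho bromination can only go to the carbon between the hydroxyl and the acyl group, which gives 12.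

**Step 10.** O-Acylation of the enolate (enol ester formation) or double acylation may compete with C-acylation, because the enolate oxygen is the less hindered site of a ketone flanked by a 2,6-disubstituted aryl group.
Fallback, from 19 and 15, returning at 21: 19 is reduced with LiAlH(OtBu)3 (THF, −78 °C) to 3,5-bis(benzyloxy)-4-methoxybenzaldehyde F3. The enolate 20 of 15 is added to F3 in an aldol reaction, which can only form the C–C bond, to give 2-(benzyloxy)-1-[3,6-bis(benzyloxy)-2-bromo-4-methoxyphenyl]-3-[3,5-bis(benzyloxy)-4-methoxyphenyl]-3-hydroxypropan-1-one F4 as a mixture of diastereomers. Oxidation of F4 with Dess–Martin periodinane gives 21; both stereocentres of F4 are lost by then.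

**Step 11.** Displacement of bromide may be slow on the electron-rich, doubly ortho-substituted ring, so that protodebromination or retro-Claisen cleavage of the diketone by traces of hydroxide takes over.
Fallback, from 15 and 19, returning at 22: the ring oxygen is put on the arene first and ring C is closed by dehydration. 15 is borylated (B2pin2, Pd(OAc)2, SPhos, KOAc, dioxane, 80 °C) to 2-(benzyloxy)-1-[3,6-bis(benzyloxy)-4-methoxy-2-(4,4,5,5-tetramethyl-1,3,2-dioxaborolan-2-yl)phenyl]ethan-1-one F5. Oxidation with NaBO3 in THF/H2O gives 2-(benzyloxy)-1-[3,6-bis(benzyloxy)-2-hydroxy-4-methoxyphenyl]ethan-1-one F6. Acylation of F6 with 19 (pyridine, DMAP) gives 3,6-bis(benzyloxy)-2-[(benzyloxy)acetyl]-5-methoxyphenyl 3,5-bis(benzyloxy)-4-methoxybenzoate F7. Baker–Venkataraman rearrangement (KOtBu, THF) gives 2-(benzyloxy)-1-[3,6-bis(benzyloxy)-2-hydroxy-4-methoxyphenyl]-3-[3,5-bis(benzyloxy)-4-methoxyphenyl]propane-1,3-dione F8. Cyclodehydration of F8 (TsOH, toluene, 80 °C) gives 22. Only the one free phenol of F8 can close the ring, so the regiochemistry is the same as in step 11.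

**Step 12.** Incomplete cleavage of one of the five benzyl ethers is possible as the polyphenol adsorbs on the catalyst, and the 5,8-hydroquinone can oxidise to the quinone during filtration and concentration if air is admitted.
Fallback, from 22, returning at 23: Lewis-acid debenzylation with BCl3 and pentamethylbenzene as cation scavenger (CH2Cl2, −78 °C, MeOH quench). This is homogeneous and involves no catalyst filtration; the low temperature is meant to spare the two methyl ethers, neither of which is next to the carbonyl group. No new compound is made on the way.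

## Further compounds

F1 | step 5 | 1-(benzyloxy)but-3-yn-2-one | C#CC(=O)COCc1ccccc1
F2 | step 5 | 2-(benzyloxy)-1-[2-(tert-butyldimethylsilyloxy)-5-hydroxy-4-methoxyphenyl]ethan-1-one | COc1cc(O[Si](C)(C)C(C)(C)C)c(C(=O)COCc2ccccc2)cc1O
F3 | step 10 | 3,5-bis(benzyloxy)-4-methoxybenzaldehyde | O=Cc1cc(OCc2ccccc2)c(OC)c(OCc2ccccc2)c1
F4 | step 10 | 2-(benzyloxy)-1-[3,6-bis(benzyloxy)-2-bromo-4-methoxyphenyl]-3-[3,5-bis(benzyloxy)-4-methoxyphenyl]-3-hydroxypropan-1-one (mixture of racemic diastereomers) | COc1cc(OCc2ccccc2)c(C(=O)C(OCc2ccccc2)C(O)c2cc(OCc3ccccc3)c(OC)c(OCc3ccccc3)c2)c(Br)c1OCc1ccccc1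
F5 | step 11 | 2-(benzyloxy)-1-[3,6-bis(benzyloxy)-4-methoxy-2-(4,4,5,5-tetramethyl-1,3,2-dioxaborolan-2-yl)phenyl]ethan-1-one | COc1cc(OCc2ccccc2)c(C(=O)COCc2ccccc2)c(B2OC(C)(C)C(C)(C)O2)c1OCc1ccccc1
F6 | step 11 | 2-(benzyloxy)-1-[3,6-bis(benzyloxy)-2-hydroxy-4-methoxyphenyl]ethan-1-one | COc1cc(OCc2ccccc2)c(C(=O)COCc2ccccc2)c(O)c1OCc1ccccc1
F7 | step 11 | 3,6-bis(benzyloxy)-2-[(benzyloxy)acetyl]-5-methoxyphenyl 3,5-bis(benzyloxy)-4-methoxybenzoate | COc1cc(OCc2ccccc2)c(C(=O)COCc2ccccc2)c(OC(=O)c2cc(OCc3ccccc3)c(OC)c(OCc3ccccc3)c2)c1OCc1ccccc1
F8 | step 11 | 2-(benzyloxy)-1-[3,6-bis(benzyloxy)-2-hydroxy-4-methoxyphenyl]-3-[3,5-bis(benzyloxy)-4-methoxyphenyl]propane-1,3-dione (racemic, in equilibrium with its enol) | COc1cc(OCc2ccccc2)c(C(=O)C(OCc2ccccc2)C(=O)c2cc(OCc3ccccc3)c(OC)c(OCc3ccccc3)c2)c(O)c1OCc1ccccc1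
F0 | step 12 | none | none
A1 | alternative 1 | 3-[3,5-bis(benzyloxy)-4-methoxyphenyl]-1-(2-hydroxy-4,6-dimethoxyphenyl)prop-2-yn-1-one | COc1cc(O)c(C(=O)C#Cc2cc(OCc3ccccc3)c(OC)c(OCc3ccccc3)c2)c(OC)c1
A2 | alternative 1 | 3-[3,5-bis(benzyloxy)-4-methoxyphenyl]prop-2-ynoic acid | OC(=O)C#Cc1cc(OCc2ccccc2)c(OC)c(OCc2ccccc2)c1
A3 | alternative 1 | 3,5-dimethoxy-2-(trimethylsilyl)phenyl trifluoromethanesulfonate | COc1cc(OC)c([Si](C)(C)C)c(OS(=O)(=O)C(F)(F)F)c1
A4 | alternative 1 | 2-[3,5-bis(benzyloxy)-4-methoxyphenyl]-5,7-dimethoxy-4H-chromen-4-one | COc1cc(OC)c2c(=O)cc(-c3cc(OCc4ccccc4)c(OC)c(OCc4ccccc4)c3)oc2c1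
A5 | alternative 2 | 2-[3,5-bis(benzyloxy)-4-methoxyphenyl]-5,7-dimethoxy-3-nitro-2H-chromene (racemic) | COc1cc(OC)c2C=C([N+](=O)[O-])C(c3cc(OCc4ccccc4)c(OC)c(OCc4ccccc4)c3)Oc2c1
A6 | alternative 2 | 2-hydroxy-4,6-dimethoxybenzaldehyde | COc1cc(O)c(C=O)c(OC)c1
A7 | alternative 2 | 1,3-bis(benzyloxy)-2-methoxy-5-[(E)-2-nitroethenyl]benzene | COc1c(OCc2ccccc2)cc(/C=C/[N+](=O)[O-])cc1OCc1ccccc1
A8 | alternative 3 | 3-(benzyloxy)-2-[3,5-bis(benzyloxy)-4-methoxyphenyl]-5,8-dihydroxy-7-methoxy-4H-chromen-4-one | COc1cc(O)c2c(=O)c(OCc3ccccc3)c(-c3cc(OCc4ccccc4)c(OC)c(OCc4ccccc4)c3)oc2c1O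
A9 | alternative 3 | 4-{5-(benzyloxy)-6-[3,5-bis(benzyloxy)-4-methoxyphenyl]-4-oxo-4H-pyran-2-yl}-4-hydroxy-3-methoxycyclobut-2-en-1-one (racemic) | COC1=CC(=O)C1(O)c1cc(=O)c(OCc2ccccc2)c(-c2cc(OCc3ccccc3)c(OC)c(OCc3ccccc3)c2)o1
A10 | alternative 3 | 3-methoxycyclobut-3-ene-1,2-dione | COC1=CC(=O)C1=O
A11 | alternative 3 | 3-(benzyloxy)-2-[3,5-bis(benzyloxy)-4-methoxyphenyl]-4H-pyran-4-one | O=c1ccoc(-c2cc(OCc3ccccc3)c(OC)c(OCc3ccccc3)c2)c1OCc1ccccc1
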